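No rate constant is given for any step here, so we work with one number read from the earlier run.

- eta: Dz 0.012 M; Ja 9 mM; run made earlier
- flask: Dz 0.012 M; Ja 6.00 mM; time 15 d

eta run (percent of the Dz and Ja together charged)

| time / d | Lx / % | Wy / % | Dz / % |
|---|---|---|---|
| 0.500 | 9 | 6 | 70 |
| 1.04 | 12 | 13 | 48 |
| 1.67 | 14 | 18 | 33 |
| 2.08 | 12 | 24 | 25 |
| 2.50 | 13 | 31 | 20 |
| 3.00 | 15 | 35 | 13 |

(each reading ± 1.5 percentage points)

- share of Lx in Lx plus Wy at 40 min
- share of Lx in Lx plus Wy at 15 d
- which of Lx and Wy there is more of at 15 d

- what was read earlier has a scatter of 1.5 percentage points, one standard deviation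

We read the table row by row, dividing Wy by Lx. This gives 0.667 at 0.500 d, 2.00 at 2.08 d, 2.38 at 2.50 d and 2.33 at 3.00 d. The ratio climbs, and with a scatter of 1.5 percentage points on each reading the last two values cannot tell us whether it is still climbing. Pooling the last two rows gives 2.36. We call this the late ratio, Wy over Lx pooled over the last two rows, and we take it as our estimate of where the ratio ends, the end state of what the field calls thermodynamic control. It is a rough estimate: the eta run still holds 13 % of Dz at 3.00 d, and the ratio may end higher.

If Lx and Wy end in equilibrium through first-order steps, the charges drop out of their end ratio, so we carry our estimate to the flask with 6.00 mM of Ja. Lx is then one part in one plus the late ratio, a share of 29.8 %.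

Now we go round once more. At 3.00 d Lx, Wy and Dz add up to 63.0 %, and over the last two rows the missing part stands to Lx as 2.61. We hand out the remaining Dz in these same proportions. That leaves the ratio as it was, so the share stands, and at 15 d the flask should hold 16.8 % of Lx and 39.5 % of Wy, with Wy ahead.

The early question is rougher. The first row gives a share of 60.0 %, and 40 min is earlier than that row, so we put the share in the flask above this reading.

The forecast, which differs from our late share, gives 60 % at 40 min and 13 % at 15 d, with Wy ahead, and adds: "The mechanism is uncertain, so the ranges are wide."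

The flask gives 80.6 % at 40 min and 26.3 % at 15 d, with Wy ahead.

    Dz ⇌ Ja (K = 0.0280, k = 5.30 × 10⁻⁵ s⁻¹)
    Dz → Lx (k = 7.40 × 10⁻⁶ s⁻¹)
    Ja → Wy (k = 1.50 × 10⁻⁵ s⁻¹)
    Lx ⇌ Wy (K = 2.80, k = 1.80 × 10⁻⁵ s⁻¹)
    Lx ⇌ Xo (K = 2.90, k = 5.10 × 10⁻⁵ s⁻¹)

In the flask Wy stands to Lx as 2.80 at 15 d, so our share of 29.8 % lies 3.5 points above the flask's, and the share is the same at 150 d. We take the same late ratio to the neighbour flask, charged with 0.048 M of Dz. It again gives 29.8 %, and with the missing part 16.8 % of Lx and 39.5 % of Wy. That neighbour flask ends with a share of 26.3 %, holding 14.9 % of Lx, 41.8 % of Wy and 43.3 % of Xo.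

The data are simulated for an exercise.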